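The easy step came first. The right-handed substrate in eta, alpha and zeta read 49.4%, 48.7% and 48.7% at 60.0 min, so I treated it as standing still and followed the left-handed substrate. In eta it read 36.1% at that time, which gives 0.326. I call this number the exposure: the natural logarithm of the left-handed substrate's starting fraction over its present fraction, which is the time integral of its fractional loss per minute. With the right-handed substrate fixed, the excess is one minus the surviving fraction over one plus it, and the surviving fraction is the exponential of minus the exposure.

| setting | eta | alpha | zeta | spring | midnight |
|---|---|---|---|---|---|
| left-handed substrate | 0.076 M | 0.076 M | 0.076 M | 0.076 M | 0.076 M |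
| right-handed substrate | 0.076 M | 0.076 M | 0.076 M | 0.076 M | 0.076 M |
| partner | 2.2 equiv (fed, over 12 min) | 3.9 equiv (fed, over 12 min) | 6.6 equiv (fed, over 12 min) | 2.00 equiv (fed, over 12 min) | 8.00 equiv (fed, over 12 min) |
| precatalyst | 10 mol% | 10 mol% | 10 mol% | 10 mol% | 10 mol% |
| added ligand | 15 mM | 15 mM | 15 mM | 15 mM | 15 mM |
| remark | run made earlier; the fed solution adds 0.25 times the starting volume | run made earlier; the fed solution adds 0.25 times the starting volume | run made earlier; the fed solution adds 0.25 times the starting volume | the fed solution adds 0.25 times the starting volume | the fed solution adds 0.25 times the starting volume |
| time |  |  |  | 80 min | 80 min |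

- eta (time / min: right-handed substrate / %, left-handed substrate / %, left-handed product / %): 5.00: 49.3, 49.5, 0; 8.00: 49.7, 50.4, 0.6; 15.0: 49.9, 48.9, 0.6; 30.0: 49.8, 46.4, 3.4; 60.0: 49.4, 36.1, 13.2
- alpha (time / min: right-handed substrate / %, left-handed substrate / %, left-handed product / %): 5.00: 50.8, 49.7, 0; 15.0: 49.2, 47.4, 2.2; 25.0: 49.0, 41.7, 6.4; 40.0: 50.3, 33.3, 15.6; 60.0: 48.7, 24.0, 25.8
- zeta (time / min: right-handed substrate / %, left-handed substrate / %, left-handed product / %): 5.00: 50.7, 49.8, 0.1; 15.0: 50.3, 45.9, 4.6; 25.0: 49.7, 36.2, 12.8; 40.0: 49.5, 23.5, 25.1; 60.0: 48.7, 12.4, 36.4

(each reading ± 0.5 percentage points)

- free catalyst is single-handed; left-handed substrate and right-handed substrate are mirror images of each other, charged as a racemate, each of them at the stated concentration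
- amounts are per litre of the starting volume; all of the dose is in the solution fed
- an excess is the difference of the two amounts in percent of their sum
- an excess is below zero if the other one leads

- the flask that ends with the higher excess of right-handed substrate over left-handed substrate among what is left of the two, or "neither" when 2 percentage points or less lies between them (spring / midnight / neither)
- excess of right-handed substrate over left-handed substrate among what is left of the two at the end, spring
- excess of right-handed substrate over left-handed substrate among what is left of the two at the end, midnight

I ran the flask slowly in my head. In the first instants little happened: at 15.0 min the left-handed product read 0.6% in eta, 2.2% in alpha and 4.6% in zeta. I read this lag as free catalyst still held in precatalyst, waiting for partner to release it.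

In the middle, the exposure of eta rose from 0.0747 at 30.0 min to 0.326 at 60.0 min, a factor of 4.36 while the time doubled. Given the scatter this is a rough reading, but it suggests a square law: free catalyst building steadily, with partner acting both in the release and in the turnover. So I scaled exposure with the square of partner times time, which gave spring 0.479 and an excess of 23.5%.

Late on, I took the release as over. Zeta then looked pseudo-first-order, with a slope of 0.0320 /min and a line running back to 16.4 min. Scaling that slope by the first power of partner and keeping the start of zeta's line gave midnight 0.0387 /min, an exposure of 2.47 and an excess of 84.4%.

The forecast, reading “a nearly perfect kinetic resolution”, named midnight, with 20% for spring and 84% for midnight. My spring figure stood above its value.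

    partner + catalyst intermediate B → free catalyst + right-handed product (k = 0.0840 /M/min)
    partner → decomposition product (k = 5.00 × 10⁻⁵ /min)
    free catalyst + left-handed substrate ⇌ catalyst intermediate A (K = 21.0 /M, k = 54.0 /M/min)
    partner + precatalyst → free catalyst + spent reagent (k = 0.220 /M/min)
    free catalyst + right-handed substrate ⇌ catalyst intermediate B (K = 6.30 /M, k = 30.0 /M/min)
    free catalyst + added ligand ⇌ idle complex, settled at all times (K = 200 /M)
    partner + catalyst intermediate A → free catalyst + left-handed product (k = 4.00 /M/min)

The simulation gave midnight as the flask with the higher excess, with 22.0% for spring and 84.4% for midnight. The neighbouring flask was spring left until 3.0 h. Scaled from 0.326, the square law gave it an exposure of 2.42 and an excess of 83.7%. With 26% of its left-handed substrate unbound, the flask showed an exposure of 1.35, less than reckoned. Its precatalyst had fallen from 16.8% of the catalyst charged at 80.0 min to 2.87% at 180 min. The excess of the neighbouring flask stood at 58.3%.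

The readings stem from a simulated flask from invented constants; the scatter is artificial.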